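**Retrosynthetic overview**

1. Ester at O-15: cleave to the O-3-silylated diterpene allylic alcohol and 32-silyloxydotriacontanoic acid; the acid comes from two C16 halves by a copper-catalysed Grignard coupling.
2. Side chain and C7=C8: C13–C16 from a terminal alkyne (methylalumination, then formaldehyde); C11, C12 and the C9 stereocentre from a Johnson–Claisen rearrangement of a ring-B C7 allylic alcohol, which also moves the double bond to C7=C8.
3. Ring B (formed second): aldol condensation C8–C9 between a 2-oxobutyl chain on C5 and a formyl group on C10.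
4. Ring A (formed first, key step): one-pot [3+3] annulation of (E)-2-methylbut-2-enal with (E)-2,2-dimethyl-5-oxohept-3-enal, forming C2–C3 (vinylogous aldol) and then C5–C10 (Michael closure).
5. Enabling feature (labdane numbering): the quaternary C10 with its methyl group and C2 are the α- and γ-carbons of a 2-methylbut-2-enal unit whose carbonyl carbon is C9, and C3 and C5 sit 1,3 across the non-enolisable gem-dimethyl carbon C4 of ring A.

Key step: step 3

Remark: positions are given in labdane numbering (C1–C20); the target is read as (3R,5S,9R,10S,13E) with a 32-hydroxydotriacontanoyl ester (carbonyl carbon plus 31 CH2) at O-15.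
Remark: the sense of induction of the cinchona primary amine in step 3 is not predicted; the pseudo-enantiomer (quinidine- or quinine-derived) that gives the (1R,4R,6R) product is the one meant.

**Route**

Step 1
Reactants: 1 3-hydroxy-2,2-dimethylpropanal; 2 diethyl (2-oxobutyl)phosphonate
Product: 3 (E)-7-hydroxy-6,6-dimethylhept-4-en-3-one
Conditions: LiCl, i-Pr2NEt, MeCN, rt
Reagents that add atoms: none
Why: Horner–Wadsworth–Emmons olefination in its mild LiCl/amine variant tolerates the free hydroxy aldehyde, and the stabilised keto-phosphonate should give the (E)-enone.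

Step 2
Reactants: 3 (E)-7-hydroxy-6,6-dimethylhept-4-en-3-one
Product: 4 (E)-2,2-dimethyl-5-oxohept-3-enal
Conditions: Dess–Martin periodinane, CH2Cl2, 0 °C → rt
Reagents that add atoms: none
Why: Dess–Martin oxidation takes the neopentyl primary alcohol to the aldehyde, which has no α-hydrogen and so cannot enolise or move into conjugation.

Step 3
Reactants: 4 (E)-2,2-dimethyl-5-oxohept-3-enal; 5 (E)-2-methylbut-2-enal (tiglaldehyde)
Product: 7 (1R,4R,6R)-4-hydroxy-1,5,5-trimethyl-6-(2-oxobutyl)cyclohex-2-ene-1-carbaldehyde, via vinylogous aldol adduct 6 (not isolated)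
Conditions: 9-amino-9-deoxy-epi-quinidine or 9-amino-9-deoxy-epi-quinine (20 mol%; the pseudo-enantiomer that delivers 7, see remark), 2-fluorobenzoic acid (40 mol%), toluene, 40 °C, 5 added by syringe pump
Reagents that add atoms: none
Why: Proposed new method: the primary amine can form an enamine only with 5 (the aldehyde of 4 has no α-hydrogen), and the resulting 2-methyl dienamine attacks through its γ-carbon C2 the unconjugated aldehyde carbon C3 of 4 (reversible vinylogous aldol, giving 6 as its iminium), after which γ-deprotonation re-forms a dienamine whose α-carbon C10 adds to the now tethered enone at C5 (intramolecular Michael) and hydrolysis releases 7. The closest known reaction types are amine-catalysed formal [3+3] annulations of enals through dienamines and amine-catalysed intramolecular Michael cyclisations of formyl enones. Ring A is closed by a 6-exo-trig attack of C10 on C5 (C5=C6 outside, C1=C2 inside the new ring). C10 and C5 are set together in this Michael step, the chiral amine shielding one face of the dienamine and a synclinal enamine–enone arrangement placing the formyl group trans to the 2-oxobutyl chain; C3 is formed reversibly, so both C3 epimers of 6 drain through the ring closure that keeps the C3–O bond pseudo-equatorial and cis to the chain on C5. The step needs γ- before α-reactivity and cross- instead of self-condensation of 5: the α-methyl group of the dienamine and the hindered β-carbon C5 suppress intermolecular α-attack, the C10–C5 bond can form only once the C2–C3 tether exists, and slow addition keeps the concentration of 5 low.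

Step 4
Reactants: 7 (1R,4R,6R)-4-hydroxy-1,5,5-trimethyl-6-(2-oxobutyl)cyclohex-2-ene-1-carbaldehyde
Product: 8 (1R,4R,6R)-4-(tert-butyldimethylsilyloxy)-1,5,5-trimethyl-6-(2-oxobutyl)cyclohex-2-ene-1-carbaldehyde
Conditions: TBSOTf, 2,6-lutidine, CH2Cl2, −78 → 0 °C
Reagents that add atoms: tert-butyldimethylsilyl trifluoromethanesulfonate, CC(C)(C)[Si](C)(C)OS(=O)(=O)C(F)(F)F
Why: Silylation of the hindered allylic alcohol with the silyl triflate protects O-3 for all later steps and should be faster than silyl enol ether formation at the ketone.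

Step 5
Reactants: 8 (1R,4R,6R)-4-(tert-butyldimethylsilyloxy)-1,5,5-trimethyl-6-(2-oxobutyl)cyclohex-2-ene-1-carbaldehyde
Product: 9 (1R,2R,4R)-4-(tert-butyldimethylsilyloxy)-1,3,3-trimethyl-2-(2-oxobutyl)cyclohexane-1-carbaldehyde
Conditions: H2 (1 atm), Pd/C, EtOAc, rt
Reagents that add atoms: none
Why: Heterogeneous hydrogenation saturates the only C=C bond (C1=C2) and leaves aldehyde, ketone and silyl ether untouched; no stereocentre is created.

Step 6
Reactants: 9 (1R,2R,4R)-4-(tert-butyldimethylsilyloxy)-1,3,3-trimethyl-2-(2-oxobutyl)cyclohexane-1-carbaldehyde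
Product: 10 (4aS,7R,8aS)-7-(tert-butyldimethylsilyloxy)-3,4a,8,8-tetramethyl-4a,5,6,7,8,8a-hexahydronaphthalen-2(1H)-one
Conditions: KOH (cat.), MeOH, 40 °C
Reagents that add atoms: none
Why: Intramolecular aldol condensation (Robinson-type ring closure): only the C8 enolate of the ethyl ketone can reach the non-enolisable C9 aldehyde through a six-membered ring, dehydration gives the C8=C9 enone, and the trans ring fusion follows from the trans formyl/2-oxobutyl relationship set in step 3.

Step 7
Reactants: 10 (4aS,7R,8aS)-7-(tert-butyldimethylsilyloxy)-3,4a,8,8-tetramethyl-4a,5,6,7,8,8a-hexahydronaphthalen-2(1H)-one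
Product: 11 (2R,4aS,7R,8aS)-7-(tert-butyldimethylsilyloxy)-3,4a,8,8-tetramethyl-1,2,4a,5,6,7,8,8a-octahydronaphthalen-2-ol
Conditions: NaBH4, CeCl3·7H2O, MeOH, −40 °C
Reagents that add atoms: none
Why: Luche reduction gives only 1,2-reduction, and hydride should arrive on the face opposite the axial C10 methyl group, so the new C7 hydroxyl is cis to that methyl group.

Step 8
Reactants: 11 (2R,4aS,7R,8aS)-7-(tert-butyldimethylsilyloxy)-3,4a,8,8-tetramethyl-1,2,4a,5,6,7,8,8a-octahydronaphthalen-2-ol
Product: 13 ethyl (3R,5S,9R,10S)-3-(tert-butyldimethylsilyloxy)-13,14,15,16-tetranorlabd-7-en-12-oate, via ketene acetal 12 (not isolated)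
Conditions: MeC(OEt)3, EtCO2H (cat.), xylene, 140 °C, EtOH distilled off
Reagents that add atoms: triethyl orthoacetate, CC(OCC)(OCC)OCC
Why: Johnson–Claisen rearrangement: the [3,3]-shift is suprafacial, so the C7–O stereocentre is traded for the C9–C11 bond on the same face (cis to the C10 methyl group) while the double bond moves to C7=C8.

Step 9
Reactants: 13 ethyl (3R,5S,9R,10S)-3-(tert-butyldimethylsilyloxy)-13,14,15,16-tetranorlabd-7-en-12-oate
Product: 14 (3R,5S,9R,10S)-3-(tert-butyldimethylsilyloxy)-13,14,15,16-tetranorlabd-7-en-12-ol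
Conditions: LiAlH4, THF, 0 °C
Reagents that add atoms: none
Why: Hydride reduction of the ester to the primary alcohol; no other reducible group is present.

Step 10
Reactants: 14 (3R,5S,9R,10S)-3-(tert-butyldimethylsilyloxy)-13,14,15,16-tetranorlabd-7-en-12-ol
Product: 15 (3R,5S,9R,10S)-3-(tert-butyldimethylsilyloxy)-12-iodo-13,14,15,16-tetranorlabd-7-ene
Conditions: I2, PPh3, imidazole, CH2Cl2, 0 °C → rt
Reagents that add atoms: iodine, II
Why: Appel-type iodination converts the unhindered primary alcohol into the iodide under neutral conditions that spare the silyl ether and the trisubstituted alkene.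

Step 11
Reactants: 15 (3R,5S,9R,10S)-3-(tert-butyldimethylsilyloxy)-12-iodo-13,14,15,16-tetranorlabd-7-ene
Product: 16 (3R,5S,9R,10S)-3-(tert-butyldimethylsilyloxy)-15,16-dinorlabd-7-en-13-yne
Conditions: LiC≡CH·H2NCH2CH2NH2, DMSO, rt
Reagents that add atoms: lithium acetylide (ethylenediamine complex), [Li]C#C
Why: SN2 alkylation of the acetylide by the primary iodide in a dipolar aprotic solvent installs C13 and C14 as a terminal alkyne.

Step 12
Reactants: 16 (3R,5S,9R,10S)-3-(tert-butyldimethylsilyloxy)-15,16-dinorlabd-7-en-13-yne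
Product: 18 (3R,5S,9R,10S,13E)-3-(tert-butyldimethylsilyloxy)labda-7,13-dien-15-ol, via alkenylalane 17 (not isolated)
Conditions: AlMe3, Cp2ZrCl2 (20 mol%), CH2Cl2, 0 °C → rt; then n-BuLi, (CH2O)n, THF, −78 °C → rt
Reagents that add atoms: trimethylaluminium, C[Al](C)C; formaldehyde (as paraformaldehyde), C=O
Why: Negishi carboalumination adds methyl and aluminium syn across the terminal alkyne (methyl to the internal carbon), and trapping the alkenylalanate with formaldehyde with retention gives the (E)-trisubstituted allylic alcohol.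

Step 13
Reactants: 19 16-bromohexadecan-1-ol
Product: 20 (16-bromohexadecyloxy)(tert-butyl)dimethylsilane
Conditions: TBSCl, imidazole, DMF, rt
Reagents that add atoms: tert-butyldimethylsilyl chloride, CC(C)(C)[Si](C)(C)Cl
Why: Standard silylation of the primary alcohol; the primary bromide is inert.

Step 14
Reactants: 20 (16-bromohexadecyloxy)(tert-butyl)dimethylsilane; 21 16-bromohexadecanoic acid
Product: 24 32-(tert-butyldimethylsilyloxy)dotriacontanoic acid, via Grignard reagent 22 (not isolated), via carboxylate salt 23 (not isolated)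
Conditions: 20, Mg, THF, 40 °C; 21, MeMgCl (1 equiv), THF, −20 °C; then combine, Li2CuCl4 (3 mol%), −20 °C → rt; aq. citric acid
Reagents that add atoms: none
Why: Copper-catalysed cross-coupling of the alkyl Grignard reagent with the primary bromide of the pre-formed carboxylate salt joins the two C16 halves, the carboxylate being inert to the Grignard reagent at low temperature.

Step 15
Reactants: 18 (3R,5S,9R,10S,13E)-3-(tert-butyldimethylsilyloxy)labda-7,13-dien-15-ol; 24 32-(tert-butyldimethylsilyloxy)dotriacontanoic acid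
Product: 25 (3R,5S,9R,10S,13E)-3-(tert-butyldimethylsilyloxy)labda-7,13-dien-15-yl 32-(tert-butyldimethylsilyloxy)dotriacontanoate
Conditions: EDC·HCl, DMAP, CH2Cl2, rt
Reagents that add atoms: none
Why: Steglich esterification of the unhindered primary allylic alcohol; O-3 and the terminal hydroxyl are silylated, so neither a second acylation nor oligomerisation of the hydroxy acid can occur.

Step 16
Reactants: 25 (3R,5S,9R,10S,13E)-3-(tert-butyldimethylsilyloxy)labda-7,13-dien-15-yl 32-(tert-butyldimethylsilyloxy)dotriacontanoate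
Product: 26 (3R,5S,9R,10S,13E)-3-hydroxylabda-7,13-dien-15-yl 32-hydroxydotriacontanoate (CNP0253650.1)
Conditions: HF·pyridine, pyridine, THF, 0 °C → rt
Reagents that add atoms: none
Why: Buffered fluoride-mediated desilylation removes both silyl ethers and should neither cleave nor migrate the allylic ester.

**Compound list**

1 | 3-hydroxy-2,2-dimethylpropanal | OCC(C)(C)C=O | starting material
2 | diethyl (2-oxobutyl)phosphonate | CCC(=O)CP(=O)(OCC)OCC | starting material
3 | (E)-7-hydroxy-6,6-dimethylhept-4-en-3-one | CCC(=O)/C=C/C(C)(C)CO | intermediate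
4 | (E)-2,2-dimethyl-5-oxohept-3-enal | CCC(=O)/C=C/C(C)(C)C=O | intermediate
5 | (E)-2-methylbut-2-enal (tiglaldehyde) | C/C=C(\C)C=O | starting material
6 | (2E,7E)-5-hydroxy-2,6,6-trimethyl-9-oxoundeca-2,7-dienal (both C5 epimers, held as its iminium with the catalyst) | O=C/C(C)=C/CC(O)C(C)(C)/C=C/C(=O)CC | intermediate
7 | (1R,4R,6R)-4-hydroxy-1,5,5-trimethyl-6-(2-oxobutyl)cyclohex-2-ene-1-carbaldehyde | O=C[C@]1(C)C=C[C@@H](O)C(C)(C)[C@H]1CC(=O)CC | intermediate
8 | (1R,4R,6R)-4-(tert-butyldimethylsilyloxy)-1,5,5-trimethyl-6-(2-oxobutyl)cyclohex-2-ene-1-carbaldehyde | O=C[C@]1(C)C=C[C@@H](O[Si](C)(C)C(C)(C)C)C(C)(C)[C@H]1CC(=O)CC | intermediate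
9 | (1R,2R,4R)-4-(tert-butyldimethylsilyloxy)-1,3,3-trimethyl-2-(2-oxobutyl)cyclohexane-1-carbaldehyde | O=C[C@]1(C)CC[C@@H](O[Si](C)(C)C(C)(C)C)C(C)(C)[C@H]1CC(=O)CC | intermediate
10 | (4aS,7R,8aS)-7-(tert-butyldimethylsilyloxy)-3,4a,8,8-tetramethyl-4a,5,6,7,8,8a-hexahydronaphthalen-2(1H)-one | CC1=C[C@]2(C)CC[C@@H](O[Si](C)(C)C(C)(C)C)C(C)(C)[C@H]2CC1=O | intermediate
11 | (2R,4aS,7R,8aS)-7-(tert-butyldimethylsilyloxy)-3,4a,8,8-tetramethyl-1,2,4a,5,6,7,8,8a-octahydronaphthalen-2-ol | CC1=C[C@]2(C)CC[C@@H](O[Si](C)(C)C(C)(C)C)C(C)(C)[C@H]2C[C@H]1O | intermediate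
12 | 1-ethoxyvinyl ether of 11 (mixed ketene acetal) | CC1=C[C@]2(C)CC[C@@H](O[Si](C)(C)C(C)(C)C)C(C)(C)[C@H]2C[C@H]1OC(=C)OCC | intermediate
13 | ethyl (3R,5S,9R,10S)-3-(tert-butyldimethylsilyloxy)-13,14,15,16-tetranorlabd-7-en-12-oate | CC1=CC[C@@H]2C(C)(C)[C@H](O[Si](C)(C)C(C)(C)C)CC[C@@]2(C)[C@@H]1CC(=O)OCC | intermediate
14 | (3R,5S,9R,10S)-3-(tert-butyldimethylsilyloxy)-13,14,15,16-tetranorlabd-7-en-12-ol | CC1=CC[C@@H]2C(C)(C)[C@H](O[Si](C)(C)C(C)(C)C)CC[C@@]2(C)[C@@H]1CCO | intermediate
15 | (3R,5S,9R,10S)-3-(tert-butyldimethylsilyloxy)-12-iodo-13,14,15,16-tetranorlabd-7-ene | CC1=CC[C@@H]2C(C)(C)[C@H](O[Si](C)(C)C(C)(C)C)CC[C@@]2(C)[C@@H]1CCI | intermediate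
16 | (3R,5S,9R,10S)-3-(tert-butyldimethylsilyloxy)-15,16-dinorlabd-7-en-13-yne | CC1=CC[C@@H]2C(C)(C)[C@H](O[Si](C)(C)C(C)(C)C)CC[C@@]2(C)[C@@H]1CCC#C | intermediate
17 | (E)-alkenyl(dimethyl)alane from methylalumination of 16 | CC1=CC[C@@H]2C(C)(C)[C@H](O[Si](C)(C)C(C)(C)C)CC[C@@]2(C)[C@@H]1CC/C(C)=C/[Al](C)C | intermediate
18 | (3R,5S,9R,10S,13E)-3-(tert-butyldimethylsilyloxy)labda-7,13-dien-15-ol | CC1=CC[C@@H]2C(C)(C)[C@H](O[Si](C)(C)C(C)(C)C)CC[C@@]2(C)[C@@H]1CC/C(C)=C/CO | intermediate
19 | 16-bromohexadecan-1-ol | OCCCCCCCCCCCCCCCCBr | starting material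
20 | (16-bromohexadecyloxy)(tert-butyl)dimethylsilane | CC(C)(C)[Si](C)(C)OCCCCCCCCCCCCCCCCBr | intermediate
21 | 16-bromohexadecanoic acid | OC(=O)CCCCCCCCCCCCCCCBr | starting material
22 | [16-(tert-butyldimethylsilyloxy)hexadecyl]magnesium bromide | CC(C)(C)[Si](C)(C)OCCCCCCCCCCCCCCCC[Mg]Br | intermediate
23 | chloromagnesium 16-bromohexadecanoate | [O-]C(=O)CCCCCCCCCCCCCCCBr.[Mg+2].[Cl-] | intermediate
24 | 32-(tert-butyldimethylsilyloxy)dotriacontanoic acid | CC(C)(C)[Si](C)(C)OCCCCCCCCCCCCCCCCCCCCCCCCCCCCCCCC(O)=O | intermediate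
25 | (3R,5S,9R,10S,13E)-3-(tert-butyldimethylsilyloxy)labda-7,13-dien-15-yl 32-(tert-butyldimethylsilyloxy)dotriacontanoate | CC1=CC[C@@H]2C(C)(C)[C@H](O[Si](C)(C)C(C)(C)C)CC[C@@]2(C)[C@@H]1CC/C(C)=C/COC(=O)CCCCCCCCCCCCCCCCCCCCCCCCCCCCCCCO[Si](C)(C)C(C)(C)C | intermediate
26 | (3R,5S,9R,10S,13E)-3-hydroxylabda-7,13-dien-15-yl 32-hydroxydotriacontanoate (CNP0253650.1) | CC1=CC[C@@H]2C(C)(C)[C@H](O)CC[C@@]2(C)[C@@H]1CC/C(C)=C/COC(=O)CCCCCCCCCCCCCCCCCCCCCCCCCCCCCCCO | target

**Step count and risks**

Total step count: 16. Longest linear sequence: 14 steps (steps 1–12, 15 and 16).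

Steps most likely to fail:

1. Step 3 (Proposed new method). The dienamine may react through its α-carbon or with a second molecule of the enal instead of at C3. The amine may also be tied up by Mannich-type addition to the aldehyde of 4, or the ring-closing Michael addition may show poor facial selectivity. The fallback uses known chemistry, sets out from 4 and 5 and comes back at 9. Compound 5 is converted with TBSOTf and Et3N into the silyl dienol ether (E)-tert-butyl[(2-methylbuta-1,3-dien-1-yl)oxy]dimethylsilane F1. An enantioselective vinylogous Mukaiyama aldol addition of F1 to the aldehyde of 4 (chiral B-phenyl oxazaborolidinone from N-tosyl-tryptophan, CH2Cl2, −78 °C) should give (2E,5R,7E)-5-hydroxy-2,6,6-trimethyl-9-oxoundeca-2,7-dienal F2, with C3 now set by the Lewis acid. Silylation (TBSOTf, 2,6-lutidine) gives (2E,5R,7E)-5-(tert-butyldimethylsilyloxy)-2,6,6-trimethyl-9-oxoundeca-2,7-dienal F3. An amine-catalysed conjugate reduction–intramolecular Michael cyclisation (Hantzsch ester, 5-benzyl-2-tert-butyl-3-methylimidazolidin-4-one trifluoroacetate, dioxane, rt) then closes ring A under control of the C3 stereocentre and delivers 9 directly, so steps 4 and 5 are not needed.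

2. Step 8. The [3,3]-shift has to form a C–C bond beside the quaternary C10, and acid-promoted loss of the allylic oxygen to a ring-B diene may outrun it. The fallback sets out from 11 and comes back at 16. Mitsunobu esterification of 11 with picolinic acid (PPh3, DIAD, THF) inverts C7 and gives (2S,4aS,7R,8aS)-7-(tert-butyldimethylsilyloxy)-3,4a,8,8-tetramethyl-1,2,4a,5,6,7,8,8a-octahydronaphthalen-2-yl pyridine-2-carboxylate F4. Anti-SN2′ substitution with 4-(trimethylsilyl)but-3-yn-1-ylmagnesium bromide and CuBr·SMe2 (THF, −40 °C) should put the chain on C9 on the face opposite the leaving group, cis to the C10 methyl group, and move the double bond to C7=C8, giving (3R,5S,9R,10S)-3-(tert-butyldimethylsilyloxy)-14-(trimethylsilyl)-15,16-dinorlabd-7-en-13-yne F5. K2CO3 in MeOH removes the C-silyl group and gives 16, so steps 9 to 11 are not needed.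

3. Step 12. Methylalumination of the alkyne may be incomplete or non-regioselective, or the alkenylalane may be protonated before formaldehyde traps it. The fallback sets out from 16 and comes back at 18. Hydration of the alkyne (NaAuCl4·2H2O cat., MeOH/H2O, 65 °C) gives the methyl ketone (3R,5S,9R,10S)-3-(tert-butyldimethylsilyloxy)-14,15-dinorlabd-7-en-13-one F6. Horner–Wadsworth–Emmons olefination with triethyl phosphonoacetate (NaH, THF) gives ethyl (3R,5S,9R,10S,13E)-3-(tert-butyldimethylsilyloxy)labda-7,13-dien-15-oate F7 after removal of the (13Z) isomer. Reduction with i-Bu2AlH (CH2Cl2, −78 °C) gives 18.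

Further compounds
F1 | step 3 | (E)-tert-butyl[(2-methylbuta-1,3-dien-1-yl)oxy]dimethylsilane | C=C/C(C)=C/O[Si](C)(C)C(C)(C)C
F2 | step 3 | (2E,5R,7E)-5-hydroxy-2,6,6-trimethyl-9-oxoundeca-2,7-dienal | O=C/C(C)=C/C[C@@H](O)C(C)(C)/C=C/C(=O)CC
F3 | step 3 | (2E,5R,7E)-5-(tert-butyldimethylsilyloxy)-2,6,6-trimethyl-9-oxoundeca-2,7-dienal | O=C/C(C)=C/C[C@@H](O[Si](C)(C)C(C)(C)C)C(C)(C)/C=C/C(=O)CC
F4 | step 8 | (2S,4aS,7R,8aS)-7-(tert-butyldimethylsilyloxy)-3,4a,8,8-tetramethyl-1,2,4a,5,6,7,8,8a-octahydronaphthalen-2-yl pyridine-2-carboxylate | CC1=C[C@]2(C)CC[C@@H](O[Si](C)(C)C(C)(C)C)C(C)(C)[C@H]2C[C@@H]1OC(=O)c1ccccn1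
F5 | step 8 | (3R,5S,9R,10S)-3-(tert-butyldimethylsilyloxy)-14-(trimethylsilyl)-15,16-dinorlabd-7-en-13-yne | CC1=CC[C@@H]2C(C)(C)[C@H](O[Si](C)(C)C(C)(C)C)CC[C@@]2(C)[C@@H]1CCC#C[Si](C)(C)C
F6 | step 12 | (3R,5S,9R,10S)-3-(tert-butyldimethylsilyloxy)-14,15-dinorlabd-7-en-13-one | CC1=CC[C@@H]2C(C)(C)[C@H](O[Si](C)(C)C(C)(C)C)CC[C@@]2(C)[C@@H]1CCC(C)=O
F7 | step 12 | ethyl (3R,5S,9R,10S,13E)-3-(tert-butyldimethylsilyloxy)labda-7,13-dien-15-oate | CC1=CC[C@@H]2C(C)(C)[C@H](O[Si](C)(C)C(C)(C)C)CC[C@@]2(C)[C@@H]1CC/C(C)=C/C(=O)OCC
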